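**Retrosynthetic overview**
1. Locants are the decalin locants of the target name (compound 21): C1 carries CH3 and the benzylic carbon C1′, C2 carries CH3, C4a is the ring-fusion CH, C5 the methylidene carbon, C8a the methyl-bearing ring-fusion carbon; ring A = C4a, C5–C8, C8a; ring B = C1–C4, C4a, C8a; α = face of H-4a.
2. End-game cuts: C5=CH2 from a C5 ketone (methylenation); C1′–aryl from an arylmagnesium reagent and a C1′ lactol; the C8–O and C1′–O bonds left by the tether are removed together by radical deoxygenation; H-2 and H-4a come from one hydroxyl-directed hydrogenation.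
3. Key cut: ring B, taken at the C4=C4a alkene level, is opened by a retro-[4+2] across C1–C8a and C2–C3: the diene C8a=C4a–C4=C3 is a 1-vinylcyclohexene built into ring A, the dienophile C1=C2 is the conjugated bond of a 2-methylallenoate.
4. Enabling feature: C1–C8a and C2–C3 are the two allylic bonds of that cyclohexene, C8 of ring A is next to C8a, and C1′ sits on C1, so a temporary ester C8–O–C1′(=O) (a γ-lactone fused at C1–C8a) ties dienophile to diene; the C8 carbinol is the only stereocentre that has to be made with a chiral reagent.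
5. Ring order: ring A (from a commercial cyclohexenone) → ring B plus the temporary γ-lactone in one step → lactone opened and the purchased arene attached.

Key step: step 6

**Remarks before the steps**
- Assumption: ethyl 2-methylbuta-2,3-dienoate is taken as a purchasable allenoate.
- TBS = tert-butyldimethylsilyl, MOM = methoxymethyl. C1′ carbinol epimers and lactol anomers are carried as mixtures because those centres are later erased.

**Step 1**
Reactants: 1 3-ethoxy-2-methylcyclohex-2-en-1-one
Product: 3 (±)-6-[(tert-butyldimethylsilyl)oxy]-3-ethoxy-2-methylcyclohex-2-en-1-one, via silyl dienol ether 2 (not isolated)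
Conditions: LiN(i-Pr)2, THF, −78 °C; t-BuMe2SiCl, DMPU, −78 → 0 °C; then mCPBA, NaHCO3, CH2Cl2, −20 → 0 °C
Reagents that add atoms: tert-butyldimethylsilyl chloride CC(C)(C)[Si](C)(C)Cl; 3-chloroperbenzoic acid OOC(=O)c1cccc(Cl)c1
Why: Kinetic α′-deprotonation and O-silylation give a 1-alkoxy-3-siloxy diene whose terminal enol carbon is epoxidised, and 1,4-silyl shift delivers the α′-silyloxy enone (Rubottom oxidation); the new centre is left racemic because it is resolved in step 3.

**Step 2**
Reactants: 3 (±)-6-[(tert-butyldimethylsilyl)oxy]-3-ethoxy-2-methylcyclohex-2-en-1-one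
Product: 5 (±)-4-[(tert-butyldimethylsilyl)oxy]-2-methyl-3-vinylcyclohex-2-en-1-one, via tertiary allylic alkoxide 4 (not isolated)
Conditions: CH2=CHMgBr, THF, 0 °C → rt; then 1 M HCl, THF, 0 °C
Reagents that add atoms: vinylmagnesium bromide C=C[Mg]Br; water O
Why: 1,2-Addition to the vinylogous ester carbonyl, then acid hydrolysis of the enol ether with loss of the tertiary hydroxyl, transposes the enone (Stork–Danheiser sequence) and puts the vinyl group on the future C4a; no new stereocentre is formed.

**Step 3**
Reactants: 5 (±)-4-[(tert-butyldimethylsilyl)oxy]-2-methyl-3-vinylcyclohex-2-en-1-one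
Product: 6 (1S,4S)-4-[(tert-butyldimethylsilyl)oxy]-2-methyl-3-vinylcyclohex-2-en-1-ol (trans)
Conditions: (R)-Me-CBS oxazaborolidine [(R)-1-methyl-3,3-diphenyltetrahydro-1H,3H-pyrrolo[1,2-c][1,3,2]oxazaborole] (0.2 equiv), catecholborane, toluene, −78 °C; chromatographic separation from the cis (1S,4R) diastereomer
Reagents that add atoms: none
Why: Corey–Bakshi–Shibata reduction under catalyst control (alkenyl flank as the large group) should give the 1S carbinol, the future C8, from both enantiomers of 5, so the racemate becomes two separable diastereomers and the trans one is carried on.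

**Step 4**
Reactants: 7 ethyl 2-methylbuta-2,3-dienoate
Product: 8 2-methylbuta-2,3-dienoic acid
Conditions: LiOH, THF/H2O, 0 °C; then 1 M HCl to pH 2
Reagents that add atoms: lithium hydroxide [Li+].[OH-]
Why: Saponification at low temperature, where hydroxide attacks the ester carbonyl faster than the allene; no stereocentre is involved.

**Step 5**
Reactants: 6 (1S,4S)-4-[(tert-butyldimethylsilyl)oxy]-2-methyl-3-vinylcyclohex-2-en-1-ol; 8 2-methylbuta-2,3-dienoic acid
Product: 9 (1S,4S)-4-[(tert-butyldimethylsilyl)oxy]-2-methyl-3-vinylcyclohex-2-en-1-yl 2-methylbuta-2,3-dienoate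
Conditions: 2-chloro-1-methylpyridinium iodide, Et3N, CH2Cl2, 0 °C → rt
Reagents that add atoms: none
Why: Mukaiyama esterification activates the acid as an acyloxypyridinium salt without a nucleophilic catalyst that would add to the allene, and the carbinol C–O bond is untouched, so the 1S centre is retained.

**Step 6**
Reactants: 9 (1S,4S)-4-[(tert-butyldimethylsilyl)oxy]-2-methyl-3-vinylcyclohex-2-en-1-yl 2-methylbuta-2,3-dienoate
Product: 10 tricyclic γ-lactone: 5β-[(tert-butyldimethylsilyl)oxy]-8α-hydroxy-1β,8aβ-dimethyl-2-methylidene-1,2,3,5,6,7,8,8a-octahydronaphthalene-1α-carboxylic acid lactone (C4=C4a)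
Conditions: toluene (0.01 M), BHT, 80 °C
Reagents that add atoms: none
Why: A thermal, concerted but asynchronous intramolecular Diels–Alder reaction joins the conjugated C1=C2 bond of the allenoate to the 1-vinylcyclohexene diene C8a=C4a–C4=C3, with the C2–C3 bond (sp carbon to the unsubstituted diene terminus) leading and the congested C1–C8a bond following. The closest known reaction type is the intramolecular Diels–Alder reaction of 2-methyl-3-vinylcyclohex-2-enyl allenoates and alkynoates, which builds the same angular γ-lactone with an 8a-methyl quaternary centre under mild heating. Ring B closes as the six-membered ring of the [4+2] event, and the temporary γ-lactone closes as the five-membered ring spanned by the three-atom tether C8–O–C1′ across the new C1–C8a bond (nonatriene-type mode). C8a is controlled by the C8 carbinol, because the short tether reaches only the α-face of the diene and leaves the 8a-methyl β; C1 is controlled by the carbonyl-endo arrangement, which gives the cis-fused lactone with the 1-methyl β and syn to the 8a-methyl, whereas the exo alternative needs a trans-fused γ-lactone on an angular tricycle and forces the α-methyl under C4a. The step needs site selectivity for C1=C2 over the distal C2=CH2 bond of the allene, secured because only C1=C2 is conjugated to the ester and only it allows the five-membered tether ring, and endo-tether selectivity, secured by the strain argument and by the pseudoaxial C8–O bond that holds the carbonyl beneath ring A. The trans-disposed 5-silyloxy group is pseudoaxial on the β-face and leaves the reacting α-face open.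

**Step 7**
Reactants: 10 tricyclic γ-lactone
Product: 11 lactol of 10 (C1′ hemiacetal, both anomers)
Conditions: i-Bu2AlH, CH2Cl2, −78 °C; aq. potassium sodium tartrate
Reagents that add atoms: none
Why: Half-reduction of the lactone (DIBAL reduction) stops at the aluminium hemiacetal at −78 °C, and the non-enolisable neopentyl carbonyl offers no other pathway; the anomeric centre is erased later.

**Step 8**
Reactants: 12 methyl 4-hydroxy-3-iodobenzoate
Product: 13 methyl 3-iodo-4-(methoxymethoxy)benzoate
Conditions: MeOCH2Cl, i-Pr2NEt, CH2Cl2, 0 °C → rt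
Reagents that add atoms: chloromethyl methyl ether COCCl
Why: O-Alkylation of the phenol (Williamson-type acetal formation) masks the acidic OH for the organomagnesium step.

**Step 9**
Reactants: 11 lactol; 13 methyl 3-iodo-4-(methoxymethoxy)benzoate
Product: 15 methyl 3-{hydroxy[5β-(tert-butyldimethylsilyloxy)-8α-hydroxy-1β,8aβ-dimethyl-2-methylidene-1,2,3,5,6,7,8,8a-octahydronaphthalen-1α-yl]methyl}-4-(methoxymethoxy)benzoate (C1′ epimers), via arylmagnesium chloride 14 (not isolated)
Conditions: 13 (3 equiv), i-PrMgCl·LiCl, THF, −40 °C; then 11, −40 → 0 °C; aq. NH4Cl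
Reagents that add atoms: none
Why: Iodine–magnesium exchange is faster than attack on the methyl ester at −40 °C, and the arylmagnesium reagent (one equivalent deprotonates the lactol, a second adds) traps the open hydroxy-aldehyde (Grignard addition); the C1′ carbinol forms as a mixture that is deoxygenated in step 12.

**Step 10**
Reactants: 15 unsaturated aryl diol
Product: 16 methyl 3-{hydroxy[5β-(tert-butyldimethylsilyloxy)-8α-hydroxy-1β,2β,8aβ-trimethyl-trans-decahydronaphthalen-1α-yl]methyl}-4-(methoxymethoxy)benzoate (H-2 α, H-4a α)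
Conditions: [Ir(cod)(PCy3)(py)]PF6 (0.1–0.2 equiv), H2 (1–5 bar), CH2Cl2, rt
Reagents that add atoms: none
Why: Hydroxyl-directed homogeneous hydrogenation: iridium bound to the α-oriented 8-OH (homoallylic to C4=C4a) and 1′-OH (homoallylic to C2=CH2) should deliver H2 to the α-face of both alkenes, setting H-4a α (trans fusion) and H-2 α (2-methyl β) under kinetic control, while the β-face is blocked by the 8a-methyl and the 5-silyloxy group.

**Step 11**
Reactants: 16 saturated aryl diol
Product: 17 bis(S-methyl dithiocarbonate) of 16 (at O-8 and O-1′)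
Conditions: NaH, imidazole (cat.), THF, 0 °C → rt; CS2; then MeI
Reagents that add atoms: carbon disulfide S=C=S; iodomethane CI
Why: Both alkoxides add to CS2 and the dithiocarbonate salts are S-methylated (xanthate formation), the small reagents reaching both hindered hydroxyls; no stereocentre is touched.

**Step 12**
Reactants: 17 bis-xanthate
Product: 18 methyl 3-{[5β-(tert-butyldimethylsilyloxy)-1β,2β,8aβ-trimethyl-trans-decahydronaphthalen-1α-yl]methyl}-4-(methoxymethoxy)benzoate
Conditions: n-Bu3SnH, AIBN, toluene, 110 °C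
Reagents that add atoms: none
Why: Barton–McCombie deoxygenation: stannyl radical addition to each C=S and β-scission give the secondary C8 radical and the benzylic C1′ radical, both reduced by Sn–H to CH2 groups, so both tether oxygens leave in one operation.

**Step 13**
Reactants: 18 protected deoxygenated compound
Product: 19 methyl 4-hydroxy-3-{[5β-hydroxy-1β,2β,8aβ-trimethyl-trans-decahydronaphthalen-1α-yl]methyl}benzoate
Conditions: 3 M HCl in MeOH, 40 °C
Reagents that add atoms: none
Why: Acid-catalysed acetal exchange removes the aryl MOM ether and methanolysis cleaves the secondary silyl ether in one operation, at a stage where the skeleton is saturated and the methyl ester is degenerate under methanolysis.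

**Step 14**
Reactants: 19 phenol alcohol
Product: 20 methyl 4-hydroxy-3-{[1β,2β,8aβ-trimethyl-5-oxo-trans-decahydronaphthalen-1α-yl]methyl}benzoate
Conditions: Dess–Martin periodinane, NaHCO3, CH2Cl2, 0 °C
Reagents that add atoms: none
Why: Dess–Martin oxidation of the axial secondary alcohol under buffered, non-enolising conditions keeps the epimerisable H-4a next to the new ketone, and the electron-poor phenol should be oxidised far more slowly.

**Step 15**
Reactants: 20 ketone
Product: 21 methyl 4-hydroxy-3-{[(1R,2S,4aS,8aS)-1,2,8a-trimethyl-5-methylidenedecahydronaphthalen-1-yl]methyl}benzoate (target)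
Conditions: Zn, CH2Br2, TiCl4, THF (reagent pre-formed at 5 °C); then 20, CH2Cl2, 0 °C → rt; aq. NaHCO3
Reagents that add atoms: dibromomethane BrCBr
Why: Takai–Lombardo methylenation: the non-basic gem-dizinc/titanium reagent converts ketones but not esters and does not enolise the ketone, so the trans ring fusion, which may be less stable than its C4a epimer, should survive; excess reagent covers the free phenol.

**Compound list**
1 | 3-ethoxy-2-methylcyclohex-2-en-1-one | CCOC1=C(C)C(=O)CCC1 | starting material
2 | tert-butyl[(3-ethoxy-2-methylcyclohexa-1,3-dien-1-yl)oxy]dimethylsilane | CCOC1=C(C)C(O[Si](C)(C)C(C)(C)C)=CCC1 | intermediate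
3 | (±)-6-[(tert-butyldimethylsilyl)oxy]-3-ethoxy-2-methylcyclohex-2-en-1-one | CCOC1=C(C)C(=O)C(O[Si](C)(C)C(C)(C)C)CC1 | intermediate
4 | (±)-6-[(tert-butyldimethylsilyl)oxy]-3-ethoxy-2-methyl-1-vinylcyclohex-2-en-1-ol (present as its magnesium alkoxide; drawn as the alcohol) | CCOC1=C(C)C(O)(C=C)C(O[Si](C)(C)C(C)(C)C)CC1 | intermediate
5 | (±)-4-[(tert-butyldimethylsilyl)oxy]-2-methyl-3-vinylcyclohex-2-en-1-one | C=CC1=C(C)C(=O)CCC1O[Si](C)(C)C(C)(C)C | intermediate
6 | (1S,4S)-4-[(tert-butyldimethylsilyl)oxy]-2-methyl-3-vinylcyclohex-2-en-1-ol | O[C@H]1CC[C@H](O[Si](C)(C)C(C)(C)C)C(C=C)=C1C | intermediate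
7 | ethyl 2-methylbuta-2,3-dienoate | CCOC(=O)C(C)=C=C | starting material
8 | 2-methylbuta-2,3-dienoic acid | C=C=C(C)C(=O)O | intermediate
9 | (1S,4S)-4-[(tert-butyldimethylsilyl)oxy]-2-methyl-3-vinylcyclohex-2-en-1-yl 2-methylbuta-2,3-dienoate | C=C=C(C)C(=O)O[C@H]1CC[C@H](O[Si](C)(C)C(C)(C)C)C(C=C)=C1C | intermediate
10 | tricyclic γ-lactone (1α-CO–O-8α; 1β-CH3; 8aβ-CH3; 5β-OTBS; C4=C4a; 2-methylidene) | O=C1O[C@H]2CC[C@H](O[Si](C)(C)C(C)(C)C)C3=CCC(=C)[C@]1(C)[C@@]23C | intermediate
11 | lactol of 10 (C1′ hemiacetal, anomeric mixture) | OC1O[C@H]2CC[C@H](O[Si](C)(C)C(C)(C)C)C3=CCC(=C)[C@]1(C)[C@@]23C | intermediate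
12 | methyl 4-hydroxy-3-iodobenzoate | COC(=O)c1ccc(O)c(I)c1 | starting material
13 | methyl 3-iodo-4-(methoxymethoxy)benzoate | COCOc1ccc(C(=O)OC)cc1I | intermediate
14 | [5-(methoxycarbonyl)-2-(methoxymethoxy)phenyl]magnesium chloride (LiCl complex) | COCOc1ccc(C(=O)OC)cc1[Mg]Cl | intermediate
15 | unsaturated aryl diol (1′-OH epimers; 8α-OH; 5β-OTBS; 1β,8aβ-dimethyl; C4=C4a; 2-methylidene) | OC(c1cc(C(=O)OC)ccc1OCOC)[C@]1(C)C(=C)CC=C2[C@@H](O[Si](C)(C)C(C)(C)C)CC[C@H](O)[C@]12C | intermediate
16 | saturated aryl diol (1′-OH epimers; 8α-OH; 5β-OTBS; 1β,2β,8aβ-trimethyl; H-2 α; H-4a α) | OC(c1cc(C(=O)OC)ccc1OCOC)[C@]1(C)[C@@H](C)CC[C@H]2[C@@H](O[Si](C)(C)C(C)(C)C)CC[C@H](O)[C@]12C | intermediate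
17 | bis(S-methyl dithiocarbonate) of 16 | CSC(=S)OC(c1cc(C(=O)OC)ccc1OCOC)[C@]1(C)[C@@H](C)CC[C@H]2[C@@H](O[Si](C)(C)C(C)(C)C)CC[C@H](OC(=S)SC)[C@]12C | intermediate
18 | methyl 3-{[5β-(tert-butyldimethylsilyloxy)-1β,2β,8aβ-trimethyl-trans-decahydronaphthalen-1α-yl]methyl}-4-(methoxymethoxy)benzoate | COCOc1ccc(C(=O)OC)cc1C[C@]1(C)[C@@H](C)CC[C@H]2[C@@H](O[Si](C)(C)C(C)(C)C)CCC[C@]12C | intermediate
19 | methyl 4-hydroxy-3-{[5β-hydroxy-1β,2β,8aβ-trimethyl-trans-decahydronaphthalen-1α-yl]methyl}benzoate | COC(=O)c1ccc(O)c(C[C@]2(C)[C@@H](C)CC[C@H]3[C@@H](O)CCC[C@]23C)c1 | intermediate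
20 | methyl 4-hydroxy-3-{[1β,2β,8aβ-trimethyl-5-oxo-trans-decahydronaphthalen-1α-yl]methyl}benzoate | COC(=O)c1ccc(O)c(C[C@]2(C)[C@@H](C)CC[C@H]3C(=O)CCC[C@]23C)c1 | intermediate
21 | methyl 4-hydroxy-3-{[(1R,2S,4aS,8aS)-1,2,8a-trimethyl-5-methylidenedecahydronaphthalen-1-yl]methyl}benzoate | C=C1CCC[C@@]2(C)[C@H]1CC[C@H](C)[C@@]2(C)Cc1cc(C(=O)OC)ccc1O | target

**Totals**
Total step count: 15. Longest linear sequence: 13 steps (steps 1–3, 5–7, 9–15, from compound 1).

**Steps most likely to fail**

1. Step 6. The cycloaddition has to join two fully substituted carbons, so it may be outrun by oligomerisation of the allenoate, by addition to the distal allene bond, or by the exo-tether mode that gives the wrong configuration at C1. The fallback sets out from 6 and returns at 16. Compound 6 would be esterified with but-2-ynoic acid (DCC, DMAP, CH2Cl2) to the but-2-ynoate ester F1. Heating in toluene (110–140 °C) should effect the intramolecular Diels–Alder reaction of the slimmer alkynoate to the cyclohexa-1,4-diene lactone F2, in which C1 is trigonal and no fusion isomerism exists. Deprotonation at the doubly allylic C3 (LiN(i-Pr)2, DMPU, THF, −78 °C) and methylation of the extended enolate at C1 with MeI should give the 1β-methyl diene lactone F3, the five-membered lactone allowing only the cis-fused product. i-Bu2AlH would give the lactol F4, arylmagnesium chloride 14 the diene diol F5, and hydroxyl-directed hydrogenation of both ring double bonds ([Ir(cod)(PCy3)(py)]PF6, H2) would return the route at 16.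

2. Step 10. Migration of the exocyclic C2 double bond into conjugation with C4=C4a before hydrogen delivery, or incomplete hydroxyl direction, would erode the α-selectivity at C2, where the product methyl is axial and syn to the 8a-methyl. The fallback sets out from 6 and returns at 16. Compound 6 would be acylated with (E)-2-methylbut-2-enoic acid (2,4,6-trichlorobenzoyl chloride, Et3N, DMAP) to the tiglate ester F6. Thermal intramolecular Diels–Alder reaction (1,2-dichlorobenzene, BHT, 180 °C) should give the lactone F7, in which the 2β-methyl is set suprafacially from the E-alkene in the cycloaddition itself. i-Bu2AlH would give the lactol F8 and arylmagnesium chloride 14 the diol F9. Only the C4=C4a bond then needs the 8-OH-directed hydrogenation, which gives 16.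

3. Step 9. The ester-bearing arylmagnesium reagent may self-condense at the temperature needed for addition to the hindered, lactol-masked aldehyde. The fallback sets out from 11 and returns at 15. Commercial 4-bromo-2-iodophenol would be protected (MeOCH2Cl, i-Pr2NEt) as 4-bromo-2-iodo-1-(methoxymethoxy)benzene F10. Selective iodine–magnesium exchange (i-PrMgCl·LiCl, THF, −40 °C) gives the ester-free arylmagnesium chloride F11, which can be warmed to rt and added to 11 to give the bromoaryl diol F12. Methoxycarbonylation (Pd(OAc)2, Xantphos, CO 1 atm, MeOH, Et3N, 70 °C) then installs the methyl ester and gives 15.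

**Further compounds**
F1 | step 6 | (1S,4S)-4-[(tert-butyldimethylsilyl)oxy]-2-methyl-3-vinylcyclohex-2-en-1-yl but-2-ynoate | CC#CC(=O)O[C@H]1CC[C@H](O[Si](C)(C)C(C)(C)C)C(C=C)=C1C
F2 | step 6 | tricyclic lactone with C1=C2 (2-methyl) and C4=C4a double bonds | O=C1O[C@H]2CC[C@H](O[Si](C)(C)C(C)(C)C)C3=CCC(C)=C1[C@@]23C
F3 | step 6 | 1β-methyl tricyclic lactone with C2=C3 and C4=C4a double bonds | O=C1O[C@H]2CC[C@H](O[Si](C)(C)C(C)(C)C)C3=CC=C(C)[C@]1(C)[C@@]23C
F4 | step 6 | lactol of F3 (anomeric mixture) | OC1O[C@H]2CC[C@H](O[Si](C)(C)C(C)(C)C)C3=CC=C(C)[C@]1(C)[C@@]23C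
F5 | step 6 | aryl diol with C2=C3 and C4=C4a double bonds (1′-OH epimers) | OC(c1cc(C(=O)OC)ccc1OCOC)[C@]1(C)C(C)=CC=C2[C@@H](O[Si](C)(C)C(C)(C)C)CC[C@H](O)[C@]12C
F6 | step 10 | (1S,4S)-4-[(tert-butyldimethylsilyl)oxy]-2-methyl-3-vinylcyclohex-2-en-1-yl (E)-2-methylbut-2-enoate | C/C=C(\C)C(=O)O[C@H]1CC[C@H](O[Si](C)(C)C(C)(C)C)C(C=C)=C1C
F7 | step 10 | tricyclic lactone with 1β,2β,8aβ-trimethyl groups and C4=C4a double bond | O=C1O[C@H]2CC[C@H](O[Si](C)(C)C(C)(C)C)C3=CC[C@H](C)[C@]1(C)[C@@]23C
F8 | step 10 | lactol of F7 (anomeric mixture) | OC1O[C@H]2CC[C@H](O[Si](C)(C)C(C)(C)C)C3=CC[C@H](C)[C@]1(C)[C@@]23C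
F9 | step 10 | aryl diol with 2β-methyl and C4=C4a double bond (1′-OH epimers) | OC(c1cc(C(=O)OC)ccc1OCOC)[C@]1(C)[C@@H](C)CC=C2[C@@H](O[Si](C)(C)C(C)(C)C)CC[C@H](O)[C@]12C
F10 | step 9 | 4-bromo-2-iodo-1-(methoxymethoxy)benzene | COCOc1ccc(Br)cc1I
F11 | step 9 | [5-bromo-2-(methoxymethoxy)phenyl]magnesium chloride (LiCl complex) | COCOc1ccc(Br)cc1[Mg]Cl
F12 | step 9 | bromoaryl analogue of diol 15 (Br in place of CO2CH3) | OC(c1cc(Br)ccc1OCOC)[C@]1(C)C(=C)CC=C2[C@@H](O[Si](C)(C)C(C)(C)C)CC[C@H](O)[C@]12C
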